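**Retrosynthetic overview**

1. The target is reached last from its tri-O-benzyl 5,7-di-O-methyl ether: BCl3 removes the benzyl groups and, through chelation to C4=O, only the peri 5-O-methyl group of the flavanone.
2. The key disconnection is C4–C4a of the flavanone pyranone ring (ring C), made by intramolecular Friedel–Crafts acylation of a (3S)-3-aryl-3-(3,5-dimethoxyphenoxy)propanoic acid. It rests on ring A of the flavanone (C4a, C5–C8, C8a), a phloroglucinol ring whose O5 and O7 differ only by one methyl group, so the symmetrical 3,5-dimethoxyphenyl ether of O1 has two equivalent ortho carbons, either of which can become C4a.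
3. The acid comes from oxidative cleavage of a terminal alkene; the O1–C2 bond comes from Mitsunobu inversion of an (R)-homoallylic alcohol with 3,5-dimethoxyphenol; the alcohol comes from Brown allylboration of a 4-(flavon-3-yloxy)benzaldehyde.
4. The aldehyde comes from SNAr of 5,7,4'-tri-O-benzylkaempferol on 4-fluorobenzaldehyde; the flavonol comes from DMDO oxidation of tri-O-benzylapigenin, made via the chalcone from 2',4',6'-trihydroxyacetophenone and 4-(benzyloxy)benzaldehyde.
5. Ring order: flavone pyranone ring first (step 3), flavanone pyranone ring last (step 10); the only stereocentre (C2) is set in step 6 and inverted in step 7.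

Key step: step 10

Assumption: the 4-aryloxybenzaldehyde of step 6 is taken to follow the facial preference established for benzaldehyde with B-allyldiisopinocampheylboranes, so the reagent derived from (−)-α-pinene adds to the Re face and gives the (R)-carbinol.

**Route**

Step 1
Reactants: 1 2',4',6'-trihydroxyacetophenone
Product: 2 1-[2,4-bis(benzyloxy)-6-hydroxyphenyl]ethan-1-one
Conditions: BnBr (2.1 equiv), K2CO3, DMF, rt
Reagents that add atoms: benzyl bromide, BrCc1ccccc1
Why: Williamson ether synthesis in which the 4-OH and one ortho OH are alkylated, while the remaining ortho OH, hydrogen-bonded to the acetyl carbonyl, is the least nucleophilic and should stay free when only two equivalents of BnBr are used.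

Step 2
Reactants: 2 1-[2,4-bis(benzyloxy)-6-hydroxyphenyl]ethan-1-one; 3 4-(benzyloxy)benzaldehyde
Product: 4 (E)-1-[2,4-bis(benzyloxy)-6-hydroxyphenyl]-3-[4-(benzyloxy)phenyl]prop-2-en-1-one
Conditions: KOH (aq.), EtOH/THF, rt
Reagents that add atoms: none
Why: Claisen–Schmidt condensation (crossed aldol with E1cB dehydration) in which the methyl ketone enolate adds to the non-enolisable aldehyde and the conjugated E-enone forms under thermodynamic control.

Step 3
Reactants: 4 (E)-1-[2,4-bis(benzyloxy)-6-hydroxyphenyl]-3-[4-(benzyloxy)phenyl]prop-2-en-1-one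
Product: 5 5,7-bis(benzyloxy)-2-[4-(benzyloxy)phenyl]-4H-chromen-4-one
Conditions: I2 (cat.), DMSO, 130 °C
Reagents that add atoms: none
Why: Iodine-catalysed oxidative cyclisation of a 2'-hydroxychalcone (oxa-Michael closure, α-iodination and loss of HI, with DMSO re-oxidising the iodide) closes the flavone pyranone ring, and catalytic iodine with a short reaction time should spare the 5-O-benzyl group.

Step 4
Reactants: 5 5,7-bis(benzyloxy)-2-[4-(benzyloxy)phenyl]-4H-chromen-4-one
Product: 7 5,7-bis(benzyloxy)-2-[4-(benzyloxy)phenyl]-3-hydroxy-4H-chromen-4-one, via flavone 2,3-epoxide 6 (not isolated)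
Conditions: DMDO (ca. 0.08 M in acetone), CH2Cl2, 0 °C to rt; evaporate; then p-TsOH·H2O (cat.), CH2Cl2, rt
Reagents that add atoms: dimethyldioxirane, CC1(C)OO1
Why: Electrophilic epoxidation of the C2=C3 enol-ether bond by neutral DMDO, followed by acid-catalysed opening of epoxide 6 at C2 (cation stabilised by O1 and the aryl group) and loss of H3, is the known flavone-to-flavonol oxidation and avoids the Algar–Flynn–Oyamada reaction, which tends to turn 6'-alkoxychalcones into aurones.

Step 5
Reactants: 7 5,7-bis(benzyloxy)-2-[4-(benzyloxy)phenyl]-3-hydroxy-4H-chromen-4-one; 8 4-fluorobenzaldehyde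
Product: 9 4-({5,7-bis(benzyloxy)-2-[4-(benzyloxy)phenyl]-4-oxo-4H-chromen-3-yl}oxy)benzaldehyde
Conditions: K2CO3, DMF (degassed, Ar), 100 °C
Reagents that add atoms: none
Why: Nucleophilic aromatic substitution (addition–elimination) in which the acidic enolic 3-OH, the only free hydroxyl, is deprotonated and displaces fluoride para to the formyl group that stabilises the Meisenheimer intermediate; oxygen is excluded because flavonolates are oxygenated in hot base, and the aldehyde is brought in only here because it would not survive the condensation and oxidation steps that build the chromone.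

Step 6
Reactants: 9 4-({5,7-bis(benzyloxy)-2-[4-(benzyloxy)phenyl]-4-oxo-4H-chromen-3-yl}oxy)benzaldehyde
Product: 11 5,7-bis(benzyloxy)-2-[4-(benzyloxy)phenyl]-3-{4-[(1R)-1-hydroxybut-3-en-1-yl]phenoxy}-4H-chromen-4-one, via diisopinocampheylborinate ester 10 (not isolated)
Conditions: (+)-Ipc2B(allyl) (from (−)-α-pinene, 1.5 equiv), THF/Et2O, −78 °C; then HOCH2CH2NH2, rt
Reagents that add atoms: (+)-B-allyldiisopinocampheylborane, C=CCB([C@H]1C[C@H]2C[C@@H]([C@@H]1C)C2(C)C)[C@H]1C[C@H]2C[C@@H]([C@@H]1C)C2(C)C
Why: Brown asymmetric allylboration through a chair-like six-membered (Zimmerman–Traxler) transition state, in which the isopinocampheyl groups derived from (−)-α-pinene direct the allyl group to the Re face of the aldehyde and so set the (R)-carbinol centre; the chromone carbonyl, a vinylogous ester, should not react at −78 °C, and the ethanolamine work-up spares it from alkaline peroxide.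

Step 7
Reactants: 11 5,7-bis(benzyloxy)-2-[4-(benzyloxy)phenyl]-3-{4-[(1R)-1-hydroxybut-3-en-1-yl]phenoxy}-4H-chromen-4-one; 12 3,5-dimethoxyphenol
Product: 13 5,7-bis(benzyloxy)-2-[4-(benzyloxy)phenyl]-3-{4-[(1S)-1-(3,5-dimethoxyphenoxy)but-3-en-1-yl]phenoxy}-4H-chromen-4-one
Conditions: PPh3, DIAD, toluene, 0 °C to rt
Reagents that add atoms: none
Why: Mitsunobu etherification in which the alkoxyphosphonium ion of 11 is displaced by the phenoxide of 12 (pKa about 9.3) in an SN2 step that inverts the centre from R to S, while the non-polar solvent and low temperature disfavour ionisation and the flavon-3-yloxy group is a weaker para donor than an alkoxy group.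

Step 8
Reactants: 13 5,7-bis(benzyloxy)-2-[4-(benzyloxy)phenyl]-3-{4-[(1S)-1-(3,5-dimethoxyphenoxy)but-3-en-1-yl]phenoxy}-4H-chromen-4-one
Product: 15 (3S)-3-[4-({5,7-bis(benzyloxy)-2-[4-(benzyloxy)phenyl]-4-oxo-4H-chromen-3-yl}oxy)phenyl]-3-(3,5-dimethoxyphenoxy)propanal, via 1,2-diol 14 (not isolated)
Conditions: OsO4 (cat.), NaIO4, 2,6-lutidine, dioxane/H2O (3:1), rt; crude aldehyde taken on at once
Reagents that add atoms: osmium tetroxide, O=[Os](=O)(=O)=O, which delivers the oxygen atoms and is re-oxidised by sodium periodate, [Na+].[O-]I(=O)(=O)=O, in water, O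
Why: Lemieux–Johnson oxidation in which OsO4 dihydroxylates the monosubstituted alkene far faster than the tetrasubstituted, carbonyl-conjugated C2=C3 bond of the chromone, NaIO4 cleaves diol 14 and re-oxidises osmium, and 2,6-lutidine buffers the mixture so that the β-aryloxy aldehyde does not eliminate; the stereocentre is not touched.

Step 9
Reactants: 15 (3S)-3-[4-({5,7-bis(benzyloxy)-2-[4-(benzyloxy)phenyl]-4-oxo-4H-chromen-3-yl}oxy)phenyl]-3-(3,5-dimethoxyphenoxy)propanal
Product: 16 (3S)-3-[4-({5,7-bis(benzyloxy)-2-[4-(benzyloxy)phenyl]-4-oxo-4H-chromen-3-yl}oxy)phenyl]-3-(3,5-dimethoxyphenoxy)propanoic acid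
Conditions: NaClO2, NaH2PO4, 2-methyl-2-butene (large excess), t-BuOH/THF/H2O, 0 °C to rt
Reagents that add atoms: sodium chlorite, [Na+].[O-]Cl=O
Why: Pinnick (Lindgren–Kraus) oxidation under a weakly acidic buffer, where the β-aryloxy group cannot leave by E1cB elimination, with a large excess of 2-methyl-2-butene to trap HOCl before it chlorinates the electron-rich dimethoxyphenoxy ring.

Step 10
Reactants: 16 (3S)-3-[4-({5,7-bis(benzyloxy)-2-[4-(benzyloxy)phenyl]-4-oxo-4H-chromen-3-yl}oxy)phenyl]-3-(3,5-dimethoxyphenoxy)propanoic acid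
Product: 18 (2S)-2-[4-({5,7-bis(benzyloxy)-2-[4-(benzyloxy)phenyl]-4-oxo-4H-chromen-3-yl}oxy)phenyl]-5,7-dimethoxy-2,3-dihydro-4H-chromen-4-one, via mixed trifluoroacetic anhydride 17 (not isolated)
Conditions: (CF3CO)2O (2 equiv), CH2Cl2 (high dilution), 0 °C; then aq. NaHCO3
Reagents that add atoms: none
Why: Intramolecular Friedel–Crafts acylation, the closest known type being the anhydride-mediated cyclisation of 3-aryloxypropanoic acids to chroman-4-ones: the acid is converted into mixed anhydride 17, an acylium equivalent, which is attacked by the carbon of the dimethoxyphenoxy ring that lies ortho to the ether oxygen and para to a methoxy group, and loss of a proton restores the arene and forms C4–C4a. The pyranone ring closes in a six-membered mode (6-exo-trig at the acyl carbon), the only one open to the three-atom tether, since the carbon between the two methoxy groups cannot reach the acyl group. No stereocentre is formed; C2, fixed by the Mitsunobu inversion, is not a reacting atom, and in the absence of base the product cannot open by a retro-oxa-Michael reaction. Because the two ortho carbons are equivalent there is no regiochemical question; what is needed is rate selectivity, ring closure having to be faster than acid ionisation of the benzylic C2–O bond and than trifluoroacetylation of the ring. This is secured by the three oxygen donors on the attacked ring, which should allow closure at 0 °C without a Lewis acid, by high dilution and by limiting the anhydride to about two equivalents.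

Step 11
Reactants: 18 (2S)-2-[4-({5,7-bis(benzyloxy)-2-[4-(benzyloxy)phenyl]-4-oxo-4H-chromen-3-yl}oxy)phenyl]-5,7-dimethoxy-2,3-dihydro-4H-chromen-4-one
Product: 19 (2S)-2-(4-{[5,7-dihydroxy-2-(4-hydroxyphenyl)-4-oxo-4H-chromen-3-yl]oxy}phenyl)-5-hydroxy-7-methoxy-2,3-dihydro-4H-chromen-4-one
Conditions: BCl3 (excess), C6HMe5, CH2Cl2, −78 °C to 0 °C; then MeOH/H2O
Reagents that add atoms: none
Why: Lewis-acid ether cleavage in which BCl3, with pentamethylbenzene as benzyl-cation trap, removes the three benzyl ethers at −78 °C without C-benzylation of the phloroglucinol rings, and on warming the boron chelated between C4=O and O5 of the flavanone delivers chloride to the peri methyl group only, the 7-methoxy group lacking such assistance; the stereocentre is not a reacting atom and the low temperature should prevent Lewis-acid opening of the pyranone ring.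

**Compound list**

1 | 2',4',6'-trihydroxyacetophenone | CC(=O)c1c(O)cc(O)cc1O | starting material
2 | 1-[2,4-bis(benzyloxy)-6-hydroxyphenyl]ethan-1-one | CC(=O)c1c(O)cc(OCc2ccccc2)cc1OCc1ccccc1 | intermediate
3 | 4-(benzyloxy)benzaldehyde | O=Cc1ccc(OCc2ccccc2)cc1 | starting material
4 | (E)-1-[2,4-bis(benzyloxy)-6-hydroxyphenyl]-3-[4-(benzyloxy)phenyl]prop-2-en-1-one | O=C(/C=C/c1ccc(OCc2ccccc2)cc1)c1c(O)cc(OCc2ccccc2)cc1OCc1ccccc1 | intermediate
5 | 5,7-bis(benzyloxy)-2-[4-(benzyloxy)phenyl]-4H-chromen-4-one (tri-O-benzylapigenin) | O=c1cc(-c2ccc(OCc3ccccc3)cc2)oc2cc(OCc3ccccc3)cc(OCc3ccccc3)c12 | intermediate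
6 | racemic flavone 2,3-epoxide, 4,6-bis(benzyloxy)-1a-[4-(benzyloxy)phenyl]-1a,7a-dihydro-7H-oxireno[2,3-b]chromen-7-one | O=C1C2OC2(c2ccc(OCc3ccccc3)cc2)Oc2cc(OCc3ccccc3)cc(OCc3ccccc3)c12 | intermediate (not isolated)
7 | 5,7-bis(benzyloxy)-2-[4-(benzyloxy)phenyl]-3-hydroxy-4H-chromen-4-one (5,7,4'-tri-O-benzylkaempferol) | O=c1c(O)c(-c2ccc(OCc3ccccc3)cc2)oc2cc(OCc3ccccc3)cc(OCc3ccccc3)c12 | intermediate
8 | 4-fluorobenzaldehyde | O=Cc1ccc(F)cc1 | starting material
9 | 4-({5,7-bis(benzyloxy)-2-[4-(benzyloxy)phenyl]-4-oxo-4H-chromen-3-yl}oxy)benzaldehyde | O=Cc1ccc(Oc2c(-c3ccc(OCc4ccccc4)cc3)oc3cc(OCc4ccccc4)cc(OCc4ccccc4)c3c2=O)cc1 | intermediate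
10 | diisopinocampheylborinate ester of (R)-alcohol 11 | C=CC[C@@H](OB([C@H]1C[C@H]2C[C@@H]([C@@H]1C)C2(C)C)[C@H]1C[C@H]2C[C@@H]([C@@H]1C)C2(C)C)c1ccc(Oc2c(-c3ccc(OCc4ccccc4)cc3)oc3cc(OCc4ccccc4)cc(OCc4ccccc4)c3c2=O)cc1 | intermediate (not isolated)
11 | 5,7-bis(benzyloxy)-2-[4-(benzyloxy)phenyl]-3-{4-[(1R)-1-hydroxybut-3-en-1-yl]phenoxy}-4H-chromen-4-one | C=CC[C@@H](O)c1ccc(Oc2c(-c3ccc(OCc4ccccc4)cc3)oc3cc(OCc4ccccc4)cc(OCc4ccccc4)c3c2=O)cc1 | intermediate
12 | 3,5-dimethoxyphenol | COc1cc(O)cc(OC)c1 | starting material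
13 | 5,7-bis(benzyloxy)-2-[4-(benzyloxy)phenyl]-3-{4-[(1S)-1-(3,5-dimethoxyphenoxy)but-3-en-1-yl]phenoxy}-4H-chromen-4-one | COc1cc(OC)cc(c1)O[C@H](c1ccc(Oc2c(-c3ccc(OCc4ccccc4)cc3)oc3cc(OCc4ccccc4)cc(OCc4ccccc4)c3c2=O)cc1)CC=C | intermediate
14 | 1,2-diol from 13, (1S)-configured at the aryloxy carbon, mixture of epimers at the new secondary carbinol | COc1cc(OC)cc(c1)O[C@H](c1ccc(Oc2c(-c3ccc(OCc4ccccc4)cc3)oc3cc(OCc4ccccc4)cc(OCc4ccccc4)c3c2=O)cc1)CC(O)CO | intermediate (not isolated)
15 | (3S)-3-[4-({5,7-bis(benzyloxy)-2-[4-(benzyloxy)phenyl]-4-oxo-4H-chromen-3-yl}oxy)phenyl]-3-(3,5-dimethoxyphenoxy)propanal | COc1cc(OC)cc(c1)O[C@H](c1ccc(Oc2c(-c3ccc(OCc4ccccc4)cc3)oc3cc(OCc4ccccc4)cc(OCc4ccccc4)c3c2=O)cc1)CC=O | intermediate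
16 | (3S)-3-[4-({5,7-bis(benzyloxy)-2-[4-(benzyloxy)phenyl]-4-oxo-4H-chromen-3-yl}oxy)phenyl]-3-(3,5-dimethoxyphenoxy)propanoic acid | COc1cc(OC)cc(c1)O[C@H](c1ccc(Oc2c(-c3ccc(OCc4ccccc4)cc3)oc3cc(OCc4ccccc4)cc(OCc4ccccc4)c3c2=O)cc1)CC(=O)O | intermediate
17 | mixed anhydride of acid 16 with trifluoroacetic acid | COc1cc(OC)cc(c1)O[C@H](c1ccc(Oc2c(-c3ccc(OCc4ccccc4)cc3)oc3cc(OCc4ccccc4)cc(OCc4ccccc4)c3c2=O)cc1)CC(=O)OC(=O)C(F)(F)F | intermediate (not isolated)
18 | (2S)-2-[4-({5,7-bis(benzyloxy)-2-[4-(benzyloxy)phenyl]-4-oxo-4H-chromen-3-yl}oxy)phenyl]-5,7-dimethoxy-2,3-dihydro-4H-chromen-4-one | COc1cc(OC)c2c(c1)O[C@H](c1ccc(Oc3c(-c4ccc(OCc5ccccc5)cc4)oc4cc(OCc5ccccc5)cc(OCc5ccccc5)c4c3=O)cc1)CC2=O | intermediate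
19 | (2S)-2-(4-{[5,7-dihydroxy-2-(4-hydroxyphenyl)-4-oxo-4H-chromen-3-yl]oxy}phenyl)-5-hydroxy-7-methoxy-2,3-dihydro-4H-chromen-4-one (CNP0173006.1) | COc1cc(O)c2c(c1)O[C@H](c1ccc(Oc3c(-c4ccc(O)cc4)oc4cc(O)cc(O)c4c3=O)cc1)CC2=O | target

**Step count and risk**

Total step count: 11. Longest linear sequence: 11 steps (from 1 to 19); compounds 3, 8 and 12 are bought.

Steps most likely to fail:

Step 10 (Friedel–Crafts closure). The benzylic C2–O bond may ionise in the trifluoroacetic acid that the step releases, leading to loss of 3,5-dimethoxyphenol, elimination to the cinnamic acid, or recombination with loss of configuration. The dimethoxyphenoxy ring may also be trifluoroacetylated before it is acylated intramolecularly. The fallback avoids acid at a benzylic ether altogether and forms C2–C1' and the stereocentre in one catalytic step; it sets out from flavonol 7 and comes back at flavanone 18. Flavonol 7 is O-arylated with 4-bromophenylboronic acid under Chan–Lam conditions (Cu(OAc)2, pyridine, 4 Å sieves, CH2Cl2, dry air, rt) to give 5,7-bis(benzyloxy)-2-[4-(benzyloxy)phenyl]-3-(4-bromophenoxy)-4H-chromen-4-one F1. Miyaura borylation (B2pin2, PdCl2(dppf), KOAc, dioxane, 80 °C) converts it into the corresponding 4-(4,4,5,5-tetramethyl-1,3,2-dioxaborolan-2-yl)phenyl ether F2. A rhodium-catalysed asymmetric 1,4-addition of Hayashi–Miyaura type of F2 to commercial 5,7-dimethoxychromone (COc1cc(OC)c2c(c1)occc2=O) then gives 18. The conditions would be [Rh(OH)(cod)]2 (cod = cycloocta-1,5-diene) with an electron-poor chiral bisphosphine of the MeO-F12-BIPHEP type, aqueous KOH, toluene, 40–60 °C, the ligand antipode being chosen to deliver the aryl group to the face that gives the 2S centre.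

Step 7 (Mitsunobu etherification). Ionisation of the activated benzylic alkoxyphosphonium ion (erosion of enantiopurity) and elimination to the 1-aryl-1,3-diene may compete with SN2 displacement. The fallback makes the other C–O bond of the ether, so the carbinol centre is never a leaving-group carbon; it sets out from aldehyde 9 and comes back at ether 13. Allylboration of 9 with the antipodal reagent (−)-Ipc2B(allyl), derived from (+)-α-pinene, under the conditions of step 6 gives 5,7-bis(benzyloxy)-2-[4-(benzyloxy)phenyl]-3-{4-[(1S)-1-hydroxybut-3-en-1-yl]phenoxy}-4H-chromen-4-one F3. Copper-catalysed O-arylation of F3 with 1-iodo-3,5-dimethoxybenzene (CuI, 3,4,7,8-tetramethyl-1,10-phenanthroline, Cs2CO3, toluene, 80–110 °C) should then give 13 with retention at the carbinol carbon.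

Step 5 (SNAr arylation of the flavonol). The hindered, delocalised flavonolate may add too slowly to the fluoroarene, and at the temperature then needed it may be degraded by traces of oxygen. The fallback replaces addition–elimination by an oxidative copper-mediated coupling at room temperature; it sets out from flavonol 7 and comes back at aldehyde 9. Chan–Lam coupling of 7 with 4-formylphenylboronic acid (Cu(OAc)2, pyridine, 4 Å sieves, CH2Cl2, dry air, rt) should give 9 directly, so this fallback makes no new compound (F0).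

**Further compounds**

F1 | step 10 | 5,7-bis(benzyloxy)-2-[4-(benzyloxy)phenyl]-3-(4-bromophenoxy)-4H-chromen-4-one | Brc1ccc(Oc2c(-c3ccc(OCc4ccccc4)cc3)oc3cc(OCc4ccccc4)cc(OCc4ccccc4)c3c2=O)cc1
F2 | step 10 | 5,7-bis(benzyloxy)-2-[4-(benzyloxy)phenyl]-3-[4-(4,4,5,5-tetramethyl-1,3,2-dioxaborolan-2-yl)phenoxy]-4H-chromen-4-one | CC1(C)OB(OC1(C)C)c1ccc(Oc2c(-c3ccc(OCc4ccccc4)cc3)oc3cc(OCc4ccccc4)cc(OCc4ccccc4)c3c2=O)cc1
F3 | step 7 | 5,7-bis(benzyloxy)-2-[4-(benzyloxy)phenyl]-3-{4-[(1S)-1-hydroxybut-3-en-1-yl]phenoxy}-4H-chromen-4-one | C=CC[C@H](O)c1ccc(Oc2c(-c3ccc(OCc4ccccc4)cc3)oc3cc(OCc4ccccc4)cc(OCc4ccccc4)c3c2=O)cc1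
F0 | step 5 | none | none
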